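**Plan**
- Retrosynthesis: the two aryl pivalate O–acyl bonds are cut first (3',5'-OH), then O1–C8a of the pyranone, then C2–C3 (aroylation of a ketone enolate), then C4–C4a (Friedel–Crafts acylation).
- Forward: ring A is acylated with the methoxyacetyl unit (C3/C4), ring B is attached as its aroyl chloride to give an open 2-methoxy-1,3-diketone, ring C is closed by anodic C–H/O–H coupling, and the pivalates are removed.
- Enabling feature: in the diketone the 2,3,4,5-tetramethoxyphenyl ring (future ring A) has a single C–H, at C6', the carbon that becomes C8a. O1 can therefore be attached there by oxidation, and ring A needs neither a fifth oxygen nor a halide.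
- Stereochemistry: none to set; the only stereocentre on the way (C2 of the diketone, racemic and labile) becomes sp2 in the ring closure.

Key step: step 5

Assumption: the target has no stereocentre, stereogenic axis or double-bond isomerism, so it is one achiral compound and no enantiocontrol is needed.
Remark: metal salts of a product that are only protonated on aqueous work-up (lithium diketonate, aluminium complex of the ketone, potassium phenoxide) are counted with that product and carry no number of their own.

**Step 1**
Reactants: 1 1,2,3,4-tetramethoxybenzene; 2 methoxyacetyl chloride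
Product: 3 2-methoxy-1-(2,3,4,5-tetramethoxyphenyl)ethan-1-one
Conditions: AlCl3 (1.2 equiv), CH2Cl2, −20 → 0 °C; ice/1 M HCl
Reagents that add atoms: none
Why: Friedel–Crafts acylation of the electron-rich arene at one of its two symmetry-equivalent C–H positions, where the ketone formed is deactivated against a second acylation and the low temperature should suppress chelation-assisted ether cleavage.

**Step 2**
Reactants: 4 3,5-dihydroxy-4-methoxybenzoic acid
Product: 6 3,5-bis(pivaloyloxy)-4-methoxybenzoic acid, via mixed pivalic anhydride 5 (not isolated)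
Conditions: PivCl (3.5 equiv), pyridine, DMAP (cat.), CH2Cl2, 0 → 25 °C; then H2O, THF, 25 °C
Reagents that add atoms: pivaloyl chloride CC(C)(C)C(=O)Cl; water O
Why: DMAP-catalysed O-acylation of both phenols also turns the carboxyl group into a mixed anhydride, and only this anhydride is hydrolysed by aqueous pyridine, the hindered aryl pivalates staying intact.

**Step 3**
Reactants: 6 3,5-bis(pivaloyloxy)-4-methoxybenzoic acid
Product: 7 3,5-bis(pivaloyloxy)-4-methoxybenzoyl chloride
Conditions: (COCl)2 (1.5 equiv), DMF (cat.), CH2Cl2, 0 → 25 °C; evaporate, use crude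
Reagents that add atoms: oxalyl chloride O=C(Cl)C(=O)Cl
Why: Acid chloride formation through the catalytic chloroiminium (Vilsmeier-type) species under neutral conditions that the aryl esters and the methyl ether tolerate.

**Step 4**
Reactants: 3 2-methoxy-1-(2,3,4,5-tetramethoxyphenyl)ethan-1-one; 7 3,5-bis(pivaloyloxy)-4-methoxybenzoyl chloride
Product: 9 1-[3,5-bis(pivaloyloxy)-4-methoxyphenyl]-2-methoxy-3-(2,3,4,5-tetramethoxyphenyl)propane-1,3-dione, via lithium enolate 8 (not isolated)
Conditions: LiHMDS (2.2 equiv), THF–toluene, −78 °C; then 7, −78 → 0 °C; aq. NH4Cl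
Reagents that add atoms: none
Why: Claisen-type C-acylation of a preformed lithium ketone enolate with an aroyl chloride, in which the second equivalent of base takes up the more acidic diketone and the hindered pivalates are far less electrophilic than the acid chloride at −78 °C.

**Step 5**
Reactants: 9 1-[3,5-bis(pivaloyloxy)-4-methoxyphenyl]-2-methoxy-3-(2,3,4,5-tetramethoxyphenyl)propane-1,3-dione
Product: 10 3',5'-bis(pivaloyloxy)-3,5,6,7,8,4'-hexamethoxyflavone
Conditions: graphite anode, Pt cathode, undivided cell, n-Bu4NPF6 (0.1 M), dry HFIP–CH2Cl2 (4:1), 5 mA cm⁻², 2.2 F mol⁻¹, 25 °C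
Reagents that add atoms: none
Why: Proposed new method: one-electron oxidation at the carbon anode should occur on the tetramethoxyaryl ring of 9, its most electron-rich π-system, and the radical cation should be captured at C6' (the only C–H of that ring, para to the 3'-methoxy group) by the oxygen of the ring-B carbonyl, either as the enol O–H or as the carbonyl oxygen followed by loss of the acidic C2–H; a second electron transfer and loss of the C6' proton then restore aromaticity while the released protons are reduced to hydrogen at the cathode. The closest known reaction types are anodic dehydrogenative C–O cyclisations, namely the lactonisation of biaryl-2-carboxylic acids to benzocoumarins and the closure of anilides to benzoxazoles in fluorinated alcohols, whereas the oxygen of a 1,3-diketone has not been used in this role. The pyranone ring closes by a 6-endo-trig-type attack of oxygen on an arene carbon (the C1'–C6' π-bond ends up inside the new ring), which forms O1–C8a and the ortho-fused ring C in one operation. No stereocentre is formed, and the labile centre at C2 of 9 becomes the sp2 carbon C3. The step needs oxidation on ring A and not on ring B, and bond formation at the C–H carbon and not ipso at the methoxy-bearing C2': the two pivalates and the aroyl group should keep ring B beyond the working potential, attack at C2' cannot be followed by proton loss and should revert, and the charge is held near 2.2 F mol⁻¹ as a safeguard although the chromone, whose ring oxygen is tied up in a vinylogous ester, should be somewhat harder to oxidise than 9.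

**Step 6**
Reactants: 10 3',5'-bis(pivaloyloxy)-3,5,6,7,8,4'-hexamethoxyflavone
Product: 11 3',5'-dihydroxy-3,5,6,7,8,4'-hexamethoxyflavone
Conditions: K2CO3 (2.5 equiv), MeOH, Ar, 25 °C; then aq. NH4Cl
Reagents that add atoms: none
Why: Base-mediated methanolysis (transesterification) of the two aryl pivalates, aryloxide being a good leaving group, under conditions to which the chromone core and the six methyl ethers should be inert.

**Compound list**
1 | 1,2,3,4-tetramethoxybenzene | COc1ccc(OC)c(OC)c1OC | starting material
2 | methoxyacetyl chloride | COCC(=O)Cl | starting material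
3 | 2-methoxy-1-(2,3,4,5-tetramethoxyphenyl)ethan-1-one | COCC(=O)c1cc(OC)c(OC)c(OC)c1OC | intermediate
4 | 3,5-dihydroxy-4-methoxybenzoic acid | COc1c(O)cc(C(=O)O)cc1O | starting material
5 | 3,5-bis(pivaloyloxy)-4-methoxybenzoic pivalic anhydride (not isolated) | COc1c(OC(=O)C(C)(C)C)cc(C(=O)OC(=O)C(C)(C)C)cc1OC(=O)C(C)(C)C | intermediate
6 | 3,5-bis(pivaloyloxy)-4-methoxybenzoic acid | COc1c(OC(=O)C(C)(C)C)cc(C(=O)O)cc1OC(=O)C(C)(C)C | intermediate
7 | 3,5-bis(pivaloyloxy)-4-methoxybenzoyl chloride | COc1c(OC(=O)C(C)(C)C)cc(C(=O)Cl)cc1OC(=O)C(C)(C)C | intermediate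
8 | lithium (Z)-2-methoxy-1-(2,3,4,5-tetramethoxyphenyl)ethen-1-olate, chelated enolate of 3 (not isolated) | [Li]O/C(=C\OC)c1cc(OC)c(OC)c(OC)c1OC | intermediate
9 | 1-[3,5-bis(pivaloyloxy)-4-methoxyphenyl]-2-methoxy-3-(2,3,4,5-tetramethoxyphenyl)propane-1,3-dione (racemic and labile at C2) | COc1cc(C(=O)C(OC)C(=O)c2cc(OC(=O)C(C)(C)C)c(OC)c(OC(=O)C(C)(C)C)c2)c(OC)c(OC)c1OC | intermediate
10 | 3',5'-bis(pivaloyloxy)-3,5,6,7,8,4'-hexamethoxyflavone | COc1c(OC(=O)C(C)(C)C)cc(-c2oc3c(OC)c(OC)c(OC)c(OC)c3c(=O)c2OC)cc1OC(=O)C(C)(C)C | intermediate
11 | 3',5'-dihydroxy-3,5,6,7,8,4'-hexamethoxyflavone | COc1c(O)cc(-c2oc3c(OC)c(OC)c(OC)c(OC)c3c(=O)c2OC)cc1O | target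

**Step count**
Total: 6 steps (convergent). Longest linear sequence: 5 steps (4 → 6 → 7 → 9 → 10 → 11, steps 2–6).

**Steps most likely to fail**

Step 5 (the new method). The anode may oxidise the diketone enol at C2 instead of ring A, the chromone formed may be oxidised further (oxidative demethylation of the para-dimethoxy pattern towards a quinone), or the oxygen may add at a methoxy-bearing carbon. In each case the C–O closure would not become the main path. The fallback uses known chemistry: the lone C–H is turned into C–Br before the diketone is built, and the same O1–C8a bond is made by copper catalysis. It sets out from ketone 3, which is brominated at its only aromatic C–H (NBS, MeCN, 25 °C) to give 1-(2-bromo-3,4,5,6-tetramethoxyphenyl)-2-methoxyethan-1-one F1. Deprotonation (LiHMDS, THF, −78 °C) gives the lithium (Z)-enolate of the bromo ketone F2, which is aroylated with 7 as in step 4 to 1-(2-bromo-3,4,5,6-tetramethoxyphenyl)-3-[3,5-bis(pivaloyloxy)-4-methoxyphenyl]-2-methoxypropane-1,3-dione F3. Intramolecular Ullmann-type O-arylation of the diketone enolate (CuI 10 mol %, 1,10-phenanthroline, K2CO3, DMF, 90 °C) closes the pyranone and returns to the route at 10. Partial loss of pivalate under these conditions would not matter, because step 6 removes both esters.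

Step 4. The ambident enolate may be acylated on oxygen (enol ester), or it may attack an aryl pivalate instead of the acid chloride. The fallback forms the C2–C3 bond by aldol addition and adjusts the oxidation level afterwards. It sets out from 7, which is reduced to 3,5-bis(pivaloyloxy)-4-methoxybenzaldehyde F4 (Rosenmund reduction: H2, Pd/BaSO4, 2,6-lutidine, toluene). Enolate 8, generated from 3 as in step 4, adds to this aldehyde at −78 °C to give 3-[3,5-bis(pivaloyloxy)-4-methoxyphenyl]-3-hydroxy-2-methoxy-1-(2,3,4,5-tetramethoxyphenyl)propan-1-one F5 as a mixture of diastereomers. Dess–Martin oxidation of the secondary alcohol (CH2Cl2, 25 °C) then returns to the route at 9.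

Step 1. The Lewis acid may cleave the methoxy group ortho to the new carbonyl through a chelate, or the side-chain methyl ether, and the ring oxygen pattern needed for step 5 would be lost. The fallback replaces electrophilic acylation by directed ortho-metalation. It sets out from 1, which is lithiated next to a methoxy group (n-BuLi, TMEDA, THF, 0 °C) to (2,3,4,5-tetramethoxyphenyl)lithium F6. Addition to N,2-dimethoxy-N-methylacetamide at −78 °C gives the chelated tetrahedral adduct lithium 2-methoxy-1-[methoxy(methyl)amino]-1-(2,3,4,5-tetramethoxyphenyl)ethan-1-olate F7, which collapses on quenching with aqueous NH4Cl and returns to the route at 3.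

**Further compounds**
F1 | step 5 | 1-(2-bromo-3,4,5,6-tetramethoxyphenyl)-2-methoxyethan-1-one | COCC(=O)c1c(Br)c(OC)c(OC)c(OC)c1OC
F2 | step 5 | lithium (Z)-1-(2-bromo-3,4,5,6-tetramethoxyphenyl)-2-methoxyethen-1-olate | [Li]O/C(=C\OC)c1c(Br)c(OC)c(OC)c(OC)c1OC
F3 | step 5 | 1-(2-bromo-3,4,5,6-tetramethoxyphenyl)-3-[3,5-bis(pivaloyloxy)-4-methoxyphenyl]-2-methoxypropane-1,3-dione (racemic) | COc1c(OC)c(OC)c(Br)c(C(=O)C(OC)C(=O)c2cc(OC(=O)C(C)(C)C)c(OC)c(OC(=O)C(C)(C)C)c2)c1OC
F4 | step 4 | 3,5-bis(pivaloyloxy)-4-methoxybenzaldehyde | COc1c(OC(=O)C(C)(C)C)cc(C=O)cc1OC(=O)C(C)(C)C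
F5 | step 4 | 3-[3,5-bis(pivaloyloxy)-4-methoxyphenyl]-3-hydroxy-2-methoxy-1-(2,3,4,5-tetramethoxyphenyl)propan-1-one (diastereomer mixture, racemic) | COc1cc(C(=O)C(OC)C(O)c2cc(OC(=O)C(C)(C)C)c(OC)c(OC(=O)C(C)(C)C)c2)c(OC)c(OC)c1OC
F6 | step 1 | (2,3,4,5-tetramethoxyphenyl)lithium | [Li]c1cc(OC)c(OC)c(OC)c1OC
F7 | step 1 | lithium 2-methoxy-1-[methoxy(methyl)amino]-1-(2,3,4,5-tetramethoxyphenyl)ethan-1-olate (racemic) | COCC(O[Li])(N(C)OC)c1cc(OC)c(OC)c(OC)c1OC
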